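**Retrosynthetic overview**
1. The OCH2–CH= bond (C1–C2) is cut last: a Pd-catalysed sp3–sp2 Suzuki–Miyaura coupling joins a coumarin-7-yloxymethyl trifluoroborate (fragment 1) to an (E)-alkenyl iodide (fragment 2), followed by desilylation.
2. The alkenyl iodide comes from a terminal alkyne by Zr-catalysed methylalumination and iodinolysis; the syn-diol next to the isopropenyl group comes from a hydroxy-directed singlet-oxygen ene reaction of a prenyl-type secondary allylic alcohol.
3. That alcohol (the C5 stereocentre) comes from prenol and a silylated propargyl chloride by Ir-catalysed enantioselective carbinol C–H propargylation.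
4. The coumarin comes from 2-methoxyresorcinol and propiolic acid by Pd-catalysed C–H alkenylation and lactonisation; 2-methoxyresorcinol comes from resorcinol by directed ortho-lithiation and oxidation.
5. Ring order: ring A (benzene) is carried in from resorcinol; ring B (the pyranone) is the only ring formed, in step 5, before the fragments are joined.

Assumption: side-chain atoms are numbered C1 (OCH2) to C8 (=CH2), so the target is the (2E,5S,6S) isomer; in step 7 whichever SEGPHOS enantiomer gives the 4S alcohol is taken.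

**Fragment 1 (steps 1–6)**

Step 1
Reactants: 1 resorcinol
Product: 2 1,3-bis(methoxymethoxy)benzene
Conditions: MOMCl (2.5 equiv), iPr2NEt (3 equiv), CH2Cl2, 0 °C → rt
Reagents that add atoms: chloromethyl methyl ether (MOMCl), COCCl
Why: Williamson-type O-alkylation protects both phenols as acetals, which then act as two cooperating directing groups for the lithiation.

Step 2
Reactants: 2 1,3-bis(methoxymethoxy)benzene
Product: 5 2,6-bis(methoxymethoxy)phenol, via aryllithium 3 (not isolated), via lithium aryltrimethoxyborate 4 (not isolated)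
Conditions: nBuLi (1.1 equiv), THF, 0 °C; B(OMe)3 (1.5 equiv), −78 °C → rt; AcOH, 30% H2O2, 0 °C → rt
Reagents that add atoms: hydrogen peroxide, OO
Why: Directed ortho-metalation at C2, flanked by both acetal oxygens, followed by borylation and boronate oxidation (C–B to C–O migration) places the third oxygen between the two ethers.

Step 3
Reactants: 5 2,6-bis(methoxymethoxy)phenol
Product: 6 2-methoxy-1,3-bis(methoxymethoxy)benzene
Conditions: MeI (1.5 equiv), K2CO3 (2 equiv), DMF, rt
Reagents that add atoms: iodomethane, CI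
Why: Williamson O-methylation of the only free phenol.

Step 4
Reactants: 6 2-methoxy-1,3-bis(methoxymethoxy)benzene
Product: 7 2-methoxybenzene-1,3-diol
Conditions: conc. HCl (cat.), MeOH, 50 °C
Reagents that add atoms: none
Why: Acid-catalysed acetal exchange with methanol removes both MOM groups and leaves the aryl methyl ether untouched.

Step 5
Reactants: 7 2-methoxybenzene-1,3-diol; 8 propiolic acid
Product: 10 7-hydroxy-8-methoxy-2H-chromen-2-one, via (Z)-cinnamic acid 9 (not isolated)
Conditions: Pd(OAc)2 (5 mol%), CF3CO2H/CH2Cl2 3:1, rt, 24 h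
Reagents that add atoms: none
Why: Fujiwara-type hydroarylation by electrophilic C–H palladation at C4 (ortho to one OH and para to the other; C4 and C6 are equivalent) adds trans across the alkyne to give the Z-acid, which lactonises, and the electron-poor coumarin does not react a second time.

Step 6
Reactants: 10 7-hydroxy-8-methoxy-2H-chromen-2-one; 11 potassium (bromomethyl)trifluoroborate
Product: 13 potassium trifluoro{[(8-methoxy-2-oxo-2H-chromen-7-yl)oxy]methyl}borate, via potassium phenoxide 12 (not isolated)
Conditions: KN(SiMe3)2 (1.0 equiv), THF, 0 °C; then 11 (1.0 equiv), THF/DMF, 60 °C; precipitate from acetone/Et2O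
Reagents that add atoms: none
Why: Williamson-type SN2 displacement of bromide on the α-halomethyl trifluoroborate by the phenoxide, the standard entry to alkoxymethyl and aryloxymethyl trifluoroborates.

**Fragment 2 (steps 7–11)**

Step 7
Reactants: 14 3-methylbut-2-en-1-ol (prenol); 15 (3-chloroprop-1-yn-1-yl)trimethylsilane
Product: 17 (4S)-6-methyl-1-(trimethylsilyl)hept-5-en-1-yn-4-ol, via 3-methylbut-2-enal 16 (not isolated)
Conditions: [Ir(cod)Cl]2 (2.5 mol%), SEGPHOS (5 mol%; the enantiomer that gives the 4S alcohol), K3PO4 (1.0 equiv), 15 (1.5 equiv), THF, 70 °C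
Reagents that add atoms: none
Why: In this Krische-type transfer-hydrogenative carbonyl propargylation the iridium catalyst dehydrogenates prenol at its carbinol C–H, converts the chloride into an allenyl/propargyl-iridium nucleophile and adds it to the transient enal inside the chiral SEGPHOS pocket, which sets the carbinol centre as 4S (sense confirmed by Mosher analysis).

Step 8
Reactants: 17 (4S)-6-methyl-1-(trimethylsilyl)hept-5-en-1-yn-4-ol
Product: 18 (4S)-6-methylhept-5-en-1-yn-4-ol
Conditions: K2CO3 (0.2 equiv), MeOH, rt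
Reagents that add atoms: none
Why: Base-catalysed methanolysis of the C(sp)–Si bond (protodesilylation) frees the terminal alkyne without touching the stereocentre.

Step 9
Reactants: 18 (4S)-6-methylhept-5-en-1-yn-4-ol
Product: 20 (3S,4S)-2-methylhept-1-en-6-yne-3,4-diol, via allylic hydroperoxide 19 (not isolated)
Conditions: O2, hν (white LED), tetraphenylporphyrin (0.2 mol%), CCl4 (or CH2Cl2), −10 °C; then PPh3 (1.1 equiv), 0 °C → rt
Reagents that add atoms: dioxygen, O=O
Why: In this hydroxy-directed Schenck ene reaction the conformer with minimal 1,3-allylic strain lets the OH hydrogen-bond and steer singlet oxygen to one alkene face, which gives the threo (3S,4S) hydroperoxide with the double bond shifted into the isopropenyl position (expected d.r. about 93:7), and PPh3 then reduces the O–O bond without touching C3.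

Step 10
Reactants: 20 (3S,4S)-2-methylhept-1-en-6-yne-3,4-diol
Product: 21 (3S,4S)-3,4-bis(tert-butyldimethylsilyloxy)-2-methylhept-1-en-6-yne
Conditions: tBuMe2SiOTf (2.5 equiv), 2,6-lutidine (4 equiv), CH2Cl2, 0 °C → rt
Reagents that add atoms: tert-butyldimethylsilyl trifluoromethanesulfonate, CC(C)(C)[Si](C)(C)OS(=O)(=O)C(F)(F)F
Why: Silyl ether formation masks both hydroxyls against AlMe3 and keeps them from interfering at palladium later.

Step 11
Reactants: 21 (3S,4S)-3,4-bis(tert-butyldimethylsilyloxy)-2-methylhept-1-en-6-yne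
Product: 23 (1E,4S,5S)-4,5-bis(tert-butyldimethylsilyloxy)-1-iodo-2,6-dimethylhepta-1,6-diene, via alkenylalane 22 (not isolated)
Conditions: AlMe3 (3 equiv), Cp2ZrCl2 (0.25 equiv), CH2Cl2, 0 °C → rt; then I2 (1.5 equiv), THF, −30 → 0 °C
Reagents that add atoms: trimethylaluminium, C[Al](C)C; iodine, II
Why: Negishi Zr-catalysed syn-carboalumination puts methyl on the internal and aluminium on the terminal alkyne carbon, and iodinolysis with retention gives the E-alkenyl iodide, while the hindered 1,1-disubstituted alkene and the silyl ethers stay inert.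

**Union and end game (steps 12–13)**

Step 12
Reactants: 13 potassium trifluoro{[(8-methoxy-2-oxo-2H-chromen-7-yl)oxy]methyl}borate; 23 (1E,4S,5S)-4,5-bis(tert-butyldimethylsilyloxy)-1-iodo-2,6-dimethylhepta-1,6-diene
Product: 25 7-{[(2E,5S,6S)-5,6-bis(tert-butyldimethylsilyloxy)-3,7-dimethylocta-2,7-dien-1-yl]oxy}-8-methoxy-2H-chromen-2-one, via boronic acid 24 (not isolated)
Conditions: 13 (1.3 equiv), Pd(OAc)2 (5 mol%), RuPhos (2-dicyclohexylphosphino-2′,6′-diisopropoxybiphenyl, 10 mol%), Cs2CO3 (3 equiv), degassed 1,4-dioxane/H2O 10:1, 85 °C; work-up with aqueous citric acid (pH 4)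
Reagents that add atoms: none
Why: Proposed new method: the E-alkenyl iodide adds oxidatively to zerovalent palladium with retention, the trifluoroborate hydrolyses slowly to boronic acid 24, whose primary CH2 group (α-oxygen, no β-hydrogen) transmetalates, and reductive elimination from the bulky RuPhos-ligated alkenyl(alkyl)palladium forms the C1–C2 bond with the E geometry intact; palladium sits trans to the tether, so Heck cyclisation onto the isopropenyl group is geometrically impossible, and the fast-reacting iodide plus the bulky monophosphine should keep the catalyst from ionising the product allyl aryl ether; the closest known reaction type is the Suzuki–Miyaura coupling of potassium alkoxymethyltrifluoroborates with aryl halides, and what is new is the coumarinyloxymethyl nucleophile combined with a trisubstituted alkenyl iodide to give an allyl aryl ether.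

Step 13
Reactants: 25 7-{[(2E,5S,6S)-5,6-bis(tert-butyldimethylsilyloxy)-3,7-dimethylocta-2,7-dien-1-yl]oxy}-8-methoxy-2H-chromen-2-one
Product: 26 7-{[(2E,5S,6S)-5,6-dihydroxy-3,7-dimethylocta-2,7-dien-1-yl]oxy}-8-methoxy-2H-chromen-2-one
Conditions: Bu4NF (3 equiv), AcOH (3 equiv), THF, 0 °C → rt
Reagents that add atoms: none
Why: Fluoride-driven Si–O cleavage (silyl ether deprotection), buffered with acetic acid so that the lactone, the allyl aryl ether and both stereocentres are left untouched.

**Compound list**
1 | resorcinol (benzene-1,3-diol) | Oc1cccc(O)c1 | starting material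
2 | 1,3-bis(methoxymethoxy)benzene | COCOc1cccc(OCOC)c1 | intermediate
3 | [2,6-bis(methoxymethoxy)phenyl]lithium | [Li]c1c(OCOC)cccc1OCOC | intermediate
4 | lithium [2,6-bis(methoxymethoxy)phenyl]trimethoxyborate | [Li+].CO[B-](OC)(OC)c1c(OCOC)cccc1OCOC | intermediate
5 | 2,6-bis(methoxymethoxy)phenol | COCOc1cccc(OCOC)c1O | intermediate
6 | 2-methoxy-1,3-bis(methoxymethoxy)benzene | COCOc1cccc(OCOC)c1OC | intermediate
7 | 2-methoxybenzene-1,3-diol | COc1c(O)cccc1O | intermediate
8 | propiolic acid (prop-2-ynoic acid) | C#CC(=O)O | starting material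
9 | (2Z)-3-(2,4-dihydroxy-3-methoxyphenyl)prop-2-enoic acid | OC(=O)/C=C\c1ccc(O)c(OC)c1O | intermediate
10 | 7-hydroxy-8-methoxy-2H-chromen-2-one | COc1c(O)ccc2ccc(=O)oc12 | intermediate
11 | potassium (bromomethyl)trifluoroborate | [K+].F[B-](F)(F)CBr | starting material
12 | potassium 8-methoxy-2-oxo-2H-chromen-7-olate | [K+].[O-]c1ccc2ccc(=O)oc2c1OC | intermediate
13 | potassium trifluoro{[(8-methoxy-2-oxo-2H-chromen-7-yl)oxy]methyl}borate | [K+].F[B-](F)(F)COc1ccc2ccc(=O)oc2c1OC | intermediate
14 | 3-methylbut-2-en-1-ol (prenol) | CC(C)=CCO | starting material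
15 | (3-chloroprop-1-yn-1-yl)trimethylsilane | C[Si](C)(C)C#CCCl | starting material
16 | 3-methylbut-2-enal | CC(C)=CC=O | intermediate
17 | (4S)-6-methyl-1-(trimethylsilyl)hept-5-en-1-yn-4-ol | CC(C)=C[C@@H](O)CC#C[Si](C)(C)C | intermediate
18 | (4S)-6-methylhept-5-en-1-yn-4-ol | CC(C)=C[C@@H](O)CC#C | intermediate
19 | (3S,4S)-3-hydroperoxy-2-methylhept-1-en-6-yn-4-ol | C=C(C)[C@H](OO)[C@@H](O)CC#C | intermediate
20 | (3S,4S)-2-methylhept-1-en-6-yne-3,4-diol | C=C(C)[C@H](O)[C@@H](O)CC#C | intermediate
21 | (3S,4S)-3,4-bis(tert-butyldimethylsilyloxy)-2-methylhept-1-en-6-yne | C=C(C)[C@H](O[Si](C)(C)C(C)(C)C)[C@@H](O[Si](C)(C)C(C)(C)C)CC#C | intermediate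
22 | [(1E,4S,5S)-4,5-bis(tert-butyldimethylsilyloxy)-2,6-dimethylhepta-1,6-dien-1-yl]dimethylalumane | C=C(C)[C@H](O[Si](C)(C)C(C)(C)C)[C@@H](O[Si](C)(C)C(C)(C)C)C/C(C)=C/[Al](C)C | intermediate
23 | (1E,4S,5S)-4,5-bis(tert-butyldimethylsilyloxy)-1-iodo-2,6-dimethylhepta-1,6-diene | C=C(C)[C@H](O[Si](C)(C)C(C)(C)C)[C@@H](O[Si](C)(C)C(C)(C)C)C/C(C)=C/I | intermediate
24 | {[(8-methoxy-2-oxo-2H-chromen-7-yl)oxy]methyl}boronic acid | OB(O)COc1ccc2ccc(=O)oc2c1OC | intermediate
25 | 7-{[(2E,5S,6S)-5,6-bis(tert-butyldimethylsilyloxy)-3,7-dimethylocta-2,7-dien-1-yl]oxy}-8-methoxy-2H-chromen-2-one | C=C(C)[C@H](O[Si](C)(C)C(C)(C)C)[C@@H](O[Si](C)(C)C(C)(C)C)C/C(C)=C/COc1ccc2ccc(=O)oc2c1OC | intermediate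
26 | 7-{[(2E,5S,6S)-5,6-dihydroxy-3,7-dimethylocta-2,7-dien-1-yl]oxy}-8-methoxy-2H-chromen-2-one | C=C(C)[C@H](O)[C@@H](O)C/C(C)=C/COc1ccc2ccc(=O)oc2c1OC | target

**Step count**
Total steps: 13. Longest linear sequence: 8 (steps 1–6, 12, 13); the other branch is 7 (steps 7–11, 12, 13).

**Three steps most likely to fail**

Step 12 (the proposed new coupling). Risks are protodeboronation of 24 to the 7-methoxy compound, slow sp3 transmetalation, and palladium ionising the product allyl aryl ether, which would scramble the alkene geometry. The fallback uses known chemistry and sets out from 21 and 10. Alkyne 21 is carboaluminated as in step 11 to alkenylalane 22, which is activated with nBuLi to give lithium butyl[(1E,4S,5S)-4,5-bis(tert-butyldimethylsilyloxy)-2,6-dimethylhepta-1,6-dien-1-yl]dimethylaluminate F1. Quenching with paraformaldehyde gives (2E,5S,6S)-5,6-bis(tert-butyldimethylsilyloxy)-3,7-dimethylocta-2,7-dien-1-ol F2. Mitsunobu etherification of F2 with phenol 10 (PPh3, diisopropyl azodicarboxylate, THF, 0 °C) forms the C1–O bond, and the route is rejoined at 25.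

Step 6 (trifluoroborate formation). The coumarin phenoxide is a weak nucleophile, and the anionic bromomethyl trifluoroborate is a sluggish electrophile; the salt may also be hard to purify. The fallback sets out from 10. Alkylation with 2-(bromomethyl)-4,4,5,5-tetramethyl-1,3,2-dioxaborolane (K2CO3, MeCN, 60 °C) proceeds through a boron-ate 1,2-shift rather than a direct SN2 and gives 8-methoxy-7-[(4,4,5,5-tetramethyl-1,3,2-dioxaborolan-2-yl)methoxy]-2H-chromen-2-one F3. Treatment with KHF2 in MeOH/H2O converts F3 into the trifluoroborate, and the route is rejoined at 13.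

Step 7 (Ir-catalysed propargylation). Risks are insufficient enantioselectivity with the enal-level substrate, conjugate reduction of the transient enal, and loss of the silyl group under the basic conditions. The fallback sets out from 16, bought as such. A chiral phosphoric acid-catalysed allenylboration with 4,4,5,5-tetramethyl-2-(propa-1,2-dien-1-yl)-1,3,2-dioxaborolane (the TRIP enantiomer that gives the S alcohol, toluene, −20 °C) proceeds through a closed six-membered transition state. It first gives the borate ester 4,4,5,5-tetramethyl-2-{[(4S)-6-methylhept-5-en-1-yn-4-yl]oxy}-1,3,2-dioxaborolane F4, which hydrolyses on work-up, and the route is rejoined at 18 (steps 7 and 8 are both replaced).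

**Further compounds**
F1 | step 12 | lithium butyl[(1E,4S,5S)-4,5-bis(tert-butyldimethylsilyloxy)-2,6-dimethylhepta-1,6-dien-1-yl]dimethylaluminate | C=C(C)[C@H](O[Si](C)(C)C(C)(C)C)[C@@H](O[Si](C)(C)C(C)(C)C)C/C(C)=C/[Al-](C)(C)CCCC.[Li+]
F2 | step 12 | (2E,5S,6S)-5,6-bis(tert-butyldimethylsilyloxy)-3,7-dimethylocta-2,7-dien-1-ol | C=C(C)[C@H](O[Si](C)(C)C(C)(C)C)[C@@H](O[Si](C)(C)C(C)(C)C)C/C(C)=C/CO
F3 | step 6 | 8-methoxy-7-[(4,4,5,5-tetramethyl-1,3,2-dioxaborolan-2-yl)methoxy]-2H-chromen-2-one | CC1(C)OB(COc2ccc3ccc(=O)oc3c2OC)OC1(C)C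
F4 | step 7 | 4,4,5,5-tetramethyl-2-{[(4S)-6-methylhept-5-en-1-yn-4-yl]oxy}-1,3,2-dioxaborolane | CC(C)=C[C@@H](OB1OC(C)(C)C(C)(C)O1)CC#C
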